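Remark: the target (C26H50O2, one 27-membered ring, 25 CH2 groups) has no stereocentre and is achiral, so "the single enantiomer given" is the compound as drawn and no step has to set or keep a configuration.

## The problem

26-Hexacosanolide is a single 27-membered ring made of the ester oxygen, the carbonyl carbon C1 and 25 methylene groups C2–C26 (fatty-acid numbering, C26 bearing the ring oxygen). It has no stereocentre, no branch and no second functional group, so nothing in the ring can direct a reaction; the ester is the only group that must be spared from strong bases and nucleophiles, which places the ring closure last. The first difficulty is the chain: no cheap building block has 26 carbons with two different end groups, and the two ends are too far apart for a reagent to tell them apart. The second is the ring: closing 27 atoms from a freely rotating chain is entropically costly and competes with oligomerisation. The feature used here lies in the atoms C1(=O)–C2H2 and in the unbroken run C3–C26. The carbonyl carbon C1 with its unsubstituted α-methylene C2 is, one oxygen atom short, the two carbons of a terminal alkyne. The remaining 24 CH2 groups form a track along which a triple bond can travel without meeting a stereocentre, a branch or a heteroatom. The lactone is therefore the mono-oxygenated cycloisomer of an achiral alkynol C26H50O.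

## Retrosynthesis

9 ⇒ 6. The ring is cut at the acyl C1–O bond and the carbonyl oxygen is removed as well, which leads through the hydroxy ketene 8 and the rhodium vinylidene 7 to hexacos-25-yn-1-ol 6. Against its neighbours: a cut at the same bond to a carboxylic acid, or at O–C26 to a carboxylate and a halide, demands a seco acid with two differentiated, protected termini, and a cut at any C–C bond demands two olefins and a later hydrogenation. In 6 the future carbonyl is a terminal alkyne that is inert until the last step and needs no protection, so the precursor is acyclic and carries only OH and C≡CH. The forward reaction must oxygenate the terminal alkyne carbon only and must capture the ketene within the same molecule.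

6 ⇒ 4. No bond is cut; the terminal triple bond C25≡C26 of 6 is transposed to the internal position C10≡C11 of hexacos-10-yn-1-ol 4. This frees the carbon–carbon disconnection from any need for a 24-carbon ω-functional piece, because every internal alkynol isomer converges on 6. The forward reaction is a contra-thermodynamic migration over 15 positions, away from the alkoxide end.

4 ⇒ 1 + 2. The sp–sp3 bond C11–C12 of 4 is cut, giving the dilithium alkoxide acetylide 3 of 10-undecyn-1-ol 1 and 1-bromopentadecane 2. Both 1 and 2 are stock chemicals, whereas cuts at other positions of the chain lead to pieces that must be made. The dianion 3 removes the need for a hydroxyl protecting group, and the forward reaction must alkylate carbon in preference to oxygen.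

## Roads not taken

Alternative 1: The most obvious cut is at the ester C–O bond, which leads to 26-hydroxyhexacosanoic acid A1, to be closed by Yamaguchi macrolactonisation. The seco acid A1 must be assembled from two ω-functional pieces with the acid and alcohol termini kept apart by protecting groups and redox adjustments, which costs roughly twice as many steps before the ring is even attempted. The chosen plan never makes a carboxyl derivative; the carbonyl oxygen arrives in the ring-closing step itself.

Alternative 2: A cut at a C=C bond far from the ester. The diene ester undec-10-en-1-yl heptadec-16-enoate A2 would undergo ring-closing metathesis to oxacycloheptacos-17-en-2-one A3, and hydrogenation of A3 would give the target. The C17 olefinic acid half of A2 is no stock building block and needs its own synthesis. Ruthenium hydride species can shift the terminal olefins of A2 before closure, giving ring-contracted homologues that differ from the target by one CH2 in 26 and would be very hard to remove after hydrogenation. Large unstrained rings such as A3 also form under ring–chain equilibrium. In the chosen plan all positional isomers funnel into one terminal alkyne and no hydrogenation is needed.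

Alternative 3: Three-component ring-expansion metathesis. A strained eight-membered cycloalkene would be inserted into dec-9-en-1-yl dec-9-enoate A4 by ring-opening/ring-closing metathesis to give oxacycloheptacosa-10,18-dien-2-one A5, and hydrogenation of A5 would follow. Strain release drives the ring opening but not the selectivity: all olefins are of the same electronic type and the product A5 stays metathesis-active. A statistical mixture of rings with zero, one and two inserted C8 units and of cycloalkene oligomers is therefore expected. Nothing in A4 secures single insertion, whereas the chosen ring closure has only one possible connectivity.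

Key step: step 3

## Route

Step 1
Reactants: 1 10-undecyn-1-ol (undec-10-yn-1-ol); 2 1-bromopentadecane
Product: 4 hexacos-10-yn-1-ol, via dilithium alkoxide acetylide 3 (not isolated)
Conditions: n-BuLi (2.1 equiv), THF/HMPA, −40 → 0 °C; then 2, 0 °C → rt; then H2O
Reagents that add atoms: none
Why: SN2 alkylation of a lithium acetylide by a primary bromide; the second equivalent of base converts the hydroxyl into a lithium alkoxide that is far less nucleophilic than the acetylide carbon, so C-alkylation should dominate without a protecting group. The position of the new internal triple bond does not matter because step 2 erases it.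

Step 2
Reactants: 4 hexacos-10-yn-1-ol
Product: 6 hexacos-25-yn-1-ol, via dipotassium alkoxide acetylide 5 (not isolated)
Conditions: KH (4 equiv), H2N(CH2)3NH2/THF, rt → 45 °C; then H2O, 0 °C
Reagents that add atoms: none
Why: Alkyne zipper reaction: potassium 3-aminopropylamide moves the triple bond along the chain by reversible propargyl/allenyl deprotonation and reprotonation, and the only irreversible exit is the terminal alkyne, removed as its potassium acetylide 5. The alkoxide end is no exit, and the unbranched C12–C26 segment has no stereocentre or substituent to block the migration or to be scrambled.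

Step 3
Reactants: 6 hexacos-25-yn-1-ol
Product: 9 26-hexacosanolide (oxacycloheptacosan-2-one), via rhodium vinylidene complex 7 (not isolated), via hydroxy ketene 8 (not isolated)
Conditions: [Rh(cod)Cl]2 (5 mol %), P(4-FC6H4)3 (20 mol %), Yb(OTf)3 (10 mol %), 4-picoline N-oxide (2 equiv), MeCN/ClCH2CH2Cl, 4 Å MS, 70 °C, slow addition of 6 (final ca. 2 mM)
Reagents that add atoms: 4-picoline N-oxide (4-methylpyridine N-oxide), Cc1cc[n+]([O-])cc1
Why: Rh(I) binds the terminal alkyne and a 1,2-hydrogen shift gives the vinylidene 7. The N-oxide oxygen attacks the electrophilic metal-bound carbon, and N–O cleavage releases 4-picoline and the ketene 8. The remote hydroxyl, assisted by Yb(III), then adds to the ketene to give the lactone. The closest known reaction type is the rhodium-catalysed oxygenative addition of alcohols to terminal alkynes, including its Rh/Yb variant for macrolactonisation of ω-alkynols. The 27-membered ring is closed at the acyl C1–O bond by addition of O–H across the ketene C1=C2 bond with the carbonyl oxygen exocyclic; a ring of this size is strain-free, so the closure has no stereoelectronic constraint. No stereocentre is formed. The step needs oxygenation at the terminal carbon only, which the vinylidene pathway secures because it requires the C≡C–H unit (hence the unsubstituted C2 of the target). It also needs intra- over intermolecular ketene capture, which is secured by catalytic generation of the ketene at low stationary concentration under slow addition and by the absence of any other nucleophile in the chain.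

## Compound list

1 | 10-undecyn-1-ol (undec-10-yn-1-ol) | C#CCCCCCCCCCO | starting material
2 | 1-bromopentadecane | CCCCCCCCCCCCCCCBr | starting material
3 | dilithium undec-10-yn-11-id-1-olate (alkoxide acetylide of 1, formed in situ) | [Li+].[Li+].[O-]CCCCCCCCCC#[C-] | intermediate
4 | hexacos-10-yn-1-ol | OCCCCCCCCCC#CCCCCCCCCCCCCCCC | intermediate
5 | dipotassium hexacos-25-yn-26-id-1-olate (alkoxide acetylide of 6, formed in situ) | [K+].[K+].[O-]CCCCCCCCCCCCCCCCCCCCCCCCC#[C-] | intermediate
6 | hexacos-25-yn-1-ol | OCCCCCCCCCCCCCCCCCCCCCCCCC#C | intermediate
7 | trans-chloro(26-hydroxyhexacos-1-en-1-ylidene)bis[tris(4-fluorophenyl)phosphine]rhodium (vinylidene complex, formed in situ) | OCCCCCCCCCCCCCCCCCCCCCCCCC=C=[Rh](Cl)(P(c1ccc(F)cc1)(c1ccc(F)cc1)c1ccc(F)cc1)P(c1ccc(F)cc1)(c1ccc(F)cc1)c1ccc(F)cc1 | intermediate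
8 | 26-hydroxyhexacos-1-en-1-one (hydroxy ketene, formed in situ) | O=C=CCCCCCCCCCCCCCCCCCCCCCCCCO | intermediate
9 | 26-hexacosanolide (oxacycloheptacosan-2-one), achiral | O=C1CCCCCCCCCCCCCCCCCCCCCCCCCO1 | target

## Step count and risks

Total step count: 3. Longest linear sequence: 3 steps (1 → 4 → 6 → 9).

Step 3 (key step). The most likely failure is intermolecular capture of the ketene by the hydroxyl of a second molecule, leading to linear and cyclic oligoesters, because the effective molarity for a 27-membered ring is low. Hydration of the ketene by traces of water and rhodium-mediated alkyne dimerisation may also compete. Fallback, from 6 back to 9: hydroboration of 6 with dicyclohexylborane (2.2 equiv, THF, 0 °C; one equivalent is consumed by the hydroxyl) should give dicyclohexyl[(E)-26-(dicyclohexylboranyloxy)hexacos-1-en-1-yl]borane F1. Oxidation in the same flask (NaBO3·4H2O) should give 26-hydroxyhexacosanal F2. Pinnick oxidation (NaClO2, NaH2PO4, 2-methyl-2-butene) should then give 26-hydroxyhexacosanoic acid F3. Yamaguchi macrolactonisation (2,4,6-trichlorobenzoyl chloride, Et3N; then DMAP, toluene, reflux, high dilution) should pass through 26-hydroxyhexacosanoic 2,4,6-trichlorobenzoic anhydride F4 and close the same C1–O bond to give 9.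

Step 2. The migration over 15 positions may stall if the dipotassium salts of the long chain precipitate, or if the amide base decays at the temperature needed for solubility. This would leave internal alkyne and allene isomers that cannot be separated from 6 and are inert in step 3. Fallback, from 1 back to 6, in which the terminal triple bond is never moved: Appel bromination of 1 (CBr4, PPh3) should give 11-bromoundec-1-yne F5. C-silylation (LiHMDS, THF, −78 °C; Me3SiCl) should give (11-bromoundec-1-yn-1-yl)trimethylsilane F6. Magnesium in THF should convert this into [11-(trimethylsilyl)undec-10-yn-1-yl]magnesium bromide F7. Li2CuCl4-catalysed sp3–sp3 coupling with bromomagnesium 15-bromopentadecan-1-olate F8, made from commercial 15-bromopentadecan-1-ol and i-PrMgCl, should give 26-(trimethylsilyl)hexacos-25-yn-1-ol F9. K2CO3 in MeOH should then remove the silyl group and give 6.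

Step 1. Competing O-alkylation of the alkoxide, or poor solubility and aggregation of the dilithio species 3, may lower conversion and give ether by-products. Fallback, from 1 back to 4: silylation of 1 (TBSCl, imidazole) should give tert-butyldimethyl(undec-10-yn-1-yloxy)silane F10. Deprotonation with n-BuLi (1 equiv) should give lithium 11-[(tert-butyldimethylsilyl)oxy]undec-1-yn-1-ide F11. Alkylation with 2 in THF/HMPA should give tert-butyl(hexacos-10-yn-1-yloxy)dimethylsilane F12. HCl in MeOH should then cleave the silyl ether and give 4.

## Further compounds

F1 | step 3 | dicyclohexyl[(E)-26-(dicyclohexylboranyloxy)hexacos-1-en-1-yl]borane | C1CCCCC1B(C1CCCCC1)OCCCCCCCCCCCCCCCCCCCCCCCC/C=C/B(C1CCCCC1)C1CCCCC1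
F2 | step 3 | 26-hydroxyhexacosanal | O=CCCCCCCCCCCCCCCCCCCCCCCCCCO
F3 | step 3 | 26-hydroxyhexacosanoic acid | OC(=O)CCCCCCCCCCCCCCCCCCCCCCCCCO
F4 | step 3 | 26-hydroxyhexacosanoic 2,4,6-trichlorobenzoic anhydride | OCCCCCCCCCCCCCCCCCCCCCCCCCC(=O)OC(=O)c1c(Cl)cc(Cl)cc1Cl
F5 | step 2 | 11-bromoundec-1-yne | C#CCCCCCCCCCBr
F6 | step 2 | (11-bromoundec-1-yn-1-yl)trimethylsilane | C[Si](C)(C)C#CCCCCCCCCCBr
F7 | step 2 | [11-(trimethylsilyl)undec-10-yn-1-yl]magnesium bromide | C[Si](C)(C)C#CCCCCCCCCC[Mg]Br
F8 | step 2 | bromomagnesium 15-bromopentadecan-1-olate | Br[Mg]OCCCCCCCCCCCCCCCBr
F9 | step 2 | 26-(trimethylsilyl)hexacos-25-yn-1-ol | C[Si](C)(C)C#CCCCCCCCCCCCCCCCCCCCCCCCCO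
F10 | step 1 | tert-butyldimethyl(undec-10-yn-1-yloxy)silane | C#CCCCCCCCCCO[Si](C)(C)C(C)(C)C
F11 | step 1 | lithium 11-[(tert-butyldimethylsilyl)oxy]undec-1-yn-1-ide | [Li+].[C-]#CCCCCCCCCCO[Si](C)(C)C(C)(C)C
F12 | step 1 | tert-butyl(hexacos-10-yn-1-yloxy)dimethylsilane | CCCCCCCCCCCCCCCC#CCCCCCCCCCO[Si](C)(C)C(C)(C)C
A1 | alternative 1 | 26-hydroxyhexacosanoic acid | OC(=O)CCCCCCCCCCCCCCCCCCCCCCCCCO
A2 | alternative 2 | undec-10-en-1-yl heptadec-16-enoate | C=CCCCCCCCCCCCCCCC(=O)OCCCCCCCCCC=C
A3 | alternative 2 | oxacycloheptacos-17-en-2-one (E/Z mixture) | O=C1CCCCCCCCCCCCCCC=CCCCCCCCCCO1
A4 | alternative 3 | dec-9-en-1-yl dec-9-enoate | C=CCCCCCCCC(=O)OCCCCCCCCC=C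
A5 | alternative 3 | oxacycloheptacosa-10,18-dien-2-one (E/Z mixture) | O=C1CCCCCCCC=CCCCCCCC=CCCCCCCCCO1
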